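**Plan**

- Retrosynthesis: (i) the (3Z)-3-en-5-ol is traced back to the 4,5-epoxide of caryophyllene oxide; (ii) the O–C8 bond and the Cα–Cβ bond of the trione ring are cut together, which opens the dihydropyran and the trione ring to an acyclic 3,5-dioxo ester carrying a C8=C13 alkene; (iii) the C13–C1′ bond is cut to an alkenylboronate and an enone ester.
- Feature used: Cβ and Oβ are one acyl group of a 2-alkyl-4,4,6,6-tetramethylcyclohexane-1,3,5-trione whose other ring carbons are quaternary. Cβ can therefore arrive as an ester carbon, Cα–H2 is the only enolisable site, and after Claisen closure the enol O–H lies six atoms from the tertiary C8.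
- Forward: the cyclobutane and the nine-membered ring come from the chiral pool; the chain is joined by Rh-catalysed 1,4-addition; the trione ring and then the dihydropyran ring are closed in one flask; the epoxide, kept as the masked allylic alcohol, is isomerised last.
- Stereochemistry: C1, C9 and C5 from (−)-caryophyllene oxide; C1′ from the (R)-BINAP–Rh catalyst; C8 in the key step, directed by C1′ and the nine-membered ring; the 3Z alkene from a syn-elimination within the ring.

Key step: step 7

Remark: caryophyllane numbering is used for the terpene part (C1/C9 ring fusion, C4/C5 oxygenated, C8 the spiro carbon, C13 its CH2 neighbour in the pyran); C1′ is the isobutyl-bearing carbon, Cα the trione carbon bonded to it, Cβ the enol-ether carbon and Oβ its oxygen. A minor geometrical isomer at C8=C13 in 9 and 10 is assumed to be carried along, since that geometry is erased in step 7.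

Step 1
Reactants: 1 2,2,4,4-tetramethylcyclobutane-1,3-dione
Product: 2 methyl 2,2,4-trimethyl-3-oxopentanoate
Conditions: NaOMe (cat.), MeOH, rt
Reagents that add atoms: methanol, CO
Why: Methoxide adds to a carbonyl of the strained, non-enolisable cyclobutane-1,3-dione and the adduct fragments (retro-Claisen ring opening) to the β-keto ester, with no stereocentre formed.

Step 2
Reactants: 2 methyl 2,2,4-trimethyl-3-oxopentanoate; 3 (E)-5-methylhex-2-enal
Product: 4 methyl (E)-5-hydroxy-2,2,4,4,9-pentamethyl-3-oxodec-6-enoate (racemic at C5)
Conditions: LiN(iPr)2, THF, −78 °C; then 3, −78 °C; AcOH quench at −78 °C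
Reagents that add atoms: none
Why: The isopropyl methine is the only acidic C–H of 2, so a single tetrasubstituted lithium enolate forms and adds 1,2 to the enal (aldol addition, cold quench against retro-aldol); the carbinol centre is racemic and is erased in step 3.

Step 3
Reactants: 4 methyl (E)-5-hydroxy-2,2,4,4,9-pentamethyl-3-oxodec-6-enoate
Product: 5 methyl (E)-2,2,4,4,9-pentamethyl-3,5-dioxodec-6-enoate
Conditions: Dess–Martin periodinane, CH2Cl2, rt
Reagents that add atoms: none
Why: Dess–Martin oxidation of the secondary allylic alcohol is neutral, so the α-quaternary β-hydroxy ketone should not undergo retro-aldol cleavage and the E-alkene is kept.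

Step 4
Reactants: 6 (−)-caryophyllene oxide
Product: 8 kobusone [(1R,4R,5R,9S)-4,5-epoxy-13-norcaryophyllan-8-one], via spiro-ozonide 7 (not isolated)
Conditions: O3, CH2Cl2, −78 °C; then PPh3, −78 °C → rt
Reagents that add atoms: ozone, [O-][O+]=O
Why: Ozonolysis with reductive work-up cleaves the only C=C bond (the 8(13)-methylene) and should leave the trisubstituted epoxide and all four stereocentres untouched.

Step 5
Reactants: 8 kobusone
Product: 9 2-{(E)-[(1R,4R,5R,9S)-4,5-epoxy-13-norcaryophyllan-8-ylidene]methyl}-4,4,5,5-tetramethyl-1,3,2-dioxaborolane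
Conditions: CH2(Bpin)2, lithium 2,2,6,6-tetramethylpiperidide, THF, 0 °C; then 8, −78 °C → rt
Reagents that add atoms: bis(pinacolatoboryl)methane, C(B1OC(C)(C)C(C)(C)O1)B1OC(C)(C)C(C)(C)O1
Why: Boron–Wittig olefination: the lithiated geminal bis(boronate) adds to the ketone at low temperature faster than it enolises it, and syn B–O elimination gives the trisubstituted alkenylboronate, with boron expected mainly anti to the branched C9.

Step 6
Reactants: 9 alkenylboronate; 5 methyl (E)-2,2,4,4,9-pentamethyl-3,5-dioxodec-6-enoate
Product: 10 methyl (7S)-7-{(E)-[(1R,4R,5R,9S)-4,5-epoxy-13-norcaryophyllan-8-ylidene]methyl}-2,2,4,4,9-pentamethyl-3,5-dioxodecanoate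
Conditions: [Rh(OH)(cod)]2 (3 mol%), (R)-BINAP (7 mol%), KOH (0.2 equiv), 1,4-dioxane/H2O 10:1, 50 °C
Reagents that add atoms: none
Why: Hayashi–Miyaura asymmetric 1,4-addition of an alkenylboron to an (E)-enone transfers the alkenyl group with retention of geometry, and the (R)-BINAP–Rh complex should select the enone face by the established model for (E)-alkyl enones, so C1′ is set by the catalyst (S in 10, the arrangement that is R in the target).

Step 7
Reactants: 10 methyl (7S)-7-{(E)-[epoxynorcaryophyllanylidene]methyl}-2,2,4,4,9-pentamethyl-3,5-dioxodecanoate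
Product: 12 (1R,4R,5R,8S,9S,1′R)-4,5-epoxide of the target skeleton (spiro dihydropyran fused to the tetramethyl-dione ring), via trione enol 11 (not isolated)
Conditions: LiN(SiMe3)2 (2.2 equiv), THF, −78 → 0 °C; CF3CO2H (2.2 equiv); then PhCF3, cobalt salen complex C36H52CoN2O2 [N,N′-bis(3,5-di-tert-butylsalicylidene)cyclohexane-1,2-diaminatocobalt] (5 mol%), N-fluoro-2,4,6-trimethylpyridinium triflate (1.2 equiv), PhSiH3 (1.2 equiv), rt, one flask
Reagents that add atoms: none
Why: LiN(SiMe3)2 removes a proton from Cα–H2, the only enolisable position of 10, and the enolate closes the trione ring onto the methyl ester (Dieckmann condensation, 6-(enolexo)-exo-trig), so that the ester carbon becomes Cβ and its carbonyl oxygen the enol O–H of 11. After protonation, a cobalt hydride transfers a hydrogen atom to C13 of the C8=C13 alkene, the tertiary C8 radical is oxidised through an alkylcobalt to a cation equivalent and is captured by the enol oxygen Oβ, which closes the dihydropyran ring (Markovnikov, formally 6-endo-trig on the alkene) and forms the O–C8 bond. The closest known reactions are the Dieckmann closure of δ-keto esters to cyclohexane-1,3-diones (dimedone type) and the Co(salen)/N-fluoropyridinium/silane hydroalkoxylation and hydroacyloxylation of trisubstituted alkenes. The new stereocentre C8 is set by the face of the planar C8 on which oxygen arrives: C1′ should direct it through a half-chair closure that places the branched C9 on the side of the new ring opposite to the isobutyl group, and this is expected to be also the peripheral face of the nine-membered ring, away from the transannular C4–C5 bridge. The step needs one reactive alkene and one O–H nucleophile, which the substrate secures by carrying C4–C5 as an epoxide (no second alkene, no free hydroxyl), and it needs the cyclobutane next to C8 to stay intact, which the radical/organocobalt pathway (no free carbocation) should secure; the alkene geometry of 10 is irrelevant because C8 passes through a planar intermediate.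

Step 8
Reactants: 12 4,5-epoxide of the target skeleton
Product: 13 tomentodione O
Conditions: Et2AlCl and lithium 2,2,6,6-tetramethylpiperidide (forms Et2Al–NC9H18 in situ, 4 equiv), toluene, 0 °C → rt; aqueous work-up
Reagents that add atoms: none
Why: Yamamoto-type isomerisation of a trisubstituted epoxide to an allylic alcohol: aluminium binds the epoxide oxygen and the amide removes, in a cyclic syn-elimination, a proton from C3 (the carbon cis to H5, not the C12 methyl, which is cis to C6); the C5–O bond is untouched so C5 keeps its configuration, and the nine-membered ring should favour the cis (Z) C3=C4 alkene over a strained trans one, while the ketones and the vinylogous ester have no acidic C–H.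

**Compound list**

1 | 2,2,4,4-tetramethylcyclobutane-1,3-dione | CC1(C)C(=O)C(C)(C)C1=O | starting material
2 | methyl 2,2,4-trimethyl-3-oxopentanoate | COC(=O)C(C)(C)C(=O)C(C)C | intermediate
3 | (E)-5-methylhex-2-enal | CC(C)C/C=C/C=O | starting material
4 | methyl (E)-5-hydroxy-2,2,4,4,9-pentamethyl-3-oxodec-6-enoate (racemic at C5) | COC(=O)C(C)(C)C(=O)C(C)(C)C(O)/C=C/CC(C)C | intermediate
5 | methyl (E)-2,2,4,4,9-pentamethyl-3,5-dioxodec-6-enoate | COC(=O)C(C)(C)C(=O)C(C)(C)C(=O)/C=C/CC(C)C | intermediate
6 | (−)-caryophyllene oxide, (1R,4R,5R,9S)-4,5-epoxycaryophyll-8(13)-ene | C[C@@]12CC[C@@H]3[C@H](CC3(C)C)C(=C)CC[C@H]1O2 | starting material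
7 | spiro-ozonide of 6 (1,2,4-trioxolane on C8/C13, both C8 epimers) | C[C@@]12CC[C@@H]3[C@H](CC3(C)C)C3(CC[C@H]1O2)OOCO3 | intermediate (not isolated)
8 | kobusone, (1R,4R,5R,9S)-4,5-epoxy-13-norcaryophyllan-8-one | C[C@@]12CC[C@@H]3[C@H](CC3(C)C)C(=O)CC[C@H]1O2 | intermediate
9 | 2-{(E)-[(1R,4R,5R,9S)-4,5-epoxy-13-norcaryophyllan-8-ylidene]methyl}-4,4,5,5-tetramethyl-1,3,2-dioxaborolane | C[C@@]12CC[C@@H]3[C@H](CC3(C)C)/C(=C/B3OC(C)(C)C(C)(C)O3)CC[C@H]1O2 | intermediate
10 | methyl (7S)-7-{(E)-[(1R,4R,5R,9S)-4,5-epoxy-13-norcaryophyllan-8-ylidene]methyl}-2,2,4,4,9-pentamethyl-3,5-dioxodecanoate | C[C@@]12CC[C@@H]3[C@H](CC3(C)C)/C(=C/[C@@H](CC(C)C)CC(=O)C(C)(C)C(=O)C(C)(C)C(=O)OC)CC[C@H]1O2 | intermediate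
11 | enol form of 2-{(1R)-1-[(E)-(4,5-epoxy-13-norcaryophyllan-8-ylidene)methyl]-3-methylbutyl}-4,4,6,6-tetramethylcyclohexane-1,3,5-trione | C[C@@]12CC[C@@H]3[C@H](CC3(C)C)/C(=C/[C@@H](CC(C)C)C3=C(O)C(C)(C)C(=O)C(C)(C)C3=O)CC[C@H]1O2 | intermediate (not isolated)
12 | (1R,4R,5R,8S,9S,1′R)-4,5-epoxide of the target skeleton (epoxide in place of the 3-ene-5-ol) | C[C@@]12CC[C@@H]3[C@H](CC3(C)C)[C@]3(CC[C@H]1O2)C[C@@H](CC(C)C)C1=C(O3)C(C)(C)C(=O)C(C)(C)C1=O | intermediate
13 | tomentodione O, (1R,5R,8S,9S,1′R,3Z) | C/C1=C/C[C@@H]2[C@H](CC2(C)C)[C@]2(CC[C@H]1O)C[C@@H](CC(C)C)C1=C(O2)C(C)(C)C(=O)C(C)(C)C1=O | target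

**Step count and risks**

Total steps: 8. Longest linear sequence: 6 (steps 1, 2, 3, 6, 7, 8); the terpene branch (steps 4, 5) joins at step 6.

Steps most likely to fail:

1. Step 7. The ring closure at C8 may show poor facial selectivity, the C8 radical/cation equivalent may be intercepted by trifluoroacetate or the epoxide oxygen, and the N-fluoropyridinium salt may fluorinate the trione at Cα before the cobalt cycle consumes it. Fallback: set out from 6 and return at 12. Compound 6 is heated with commercial syncarpic acid and 3-methylbutanal under Knoevenagel conditions (NaOAc, AcOH); the heterodiene 2-(3-methylbutylidene)-4,4,6,6-tetramethylcyclohexane-1,3,5-trione F1 forms in situ and adds to the 8(13)-alkene by inverse-demand hetero-Diels–Alder reaction. C8 and C1′ then arise together under substrate control, and 12 is separated from its diastereomers.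

2. Step 8. The amide may remove a proton from the C12 methyl instead of C3 (exocyclic alkene), give alkene isomers, or the aluminium reagent may attack the ketones. Fallback: set out from 6 and return at 13. The epoxide-to-allylic-alcohol isomerisation is moved to the start, where (3Z)-caryophylla-3,8(13)-dien-5-ol F2 can be separated from regio- and geometrical isomers on a simple substrate. F2, syncarpic acid and 3-methylbutanal are then combined as above (heterodiene F1) to give 13 directly by hetero-Diels–Alder reaction, the free hydroxyl being tolerated.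

3. Step 6. Transmetalation of the hindered trisubstituted alkenylboronate may be slow and lose out to protodeboronation, hydroxide may cleave the non-enolisable β-dicarbonyl chain of 5 (retro-Claisen), or face selection on the bulky acyl enone may be insufficient. Fallback: set out from 9 (with 3 and 2) and return at 10. Compound 9 is converted with KHF2 into the potassium alkenyltrifluoroborate F3. Iminium catalysis with a chiral imidazolidinone (antipode chosen for the S adduct, HF additive) adds F3 to enal 3 to give the β-alkenyl aldehyde (3S)-3-{(E)-[epoxynorcaryophyllanylidene]methyl}-5-methylhexanal F4. The lithium enolate of 2 adds to F4 to give the β-hydroxy ketone F5, and Dess–Martin oxidation converts F5 into 10.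

**Further compounds**

F1 | step 7 | 2-(3-methylbutylidene)-4,4,6,6-tetramethylcyclohexane-1,3,5-trione | CC(C)CC=C1C(=O)C(C)(C)C(=O)C(C)(C)C1=O
F2 | step 8 | (1R,5R,9S,3Z)-caryophylla-3,8(13)-dien-5-ol | C/C1=C/C[C@@H]2[C@H](CC2(C)C)C(=C)CC[C@H]1O
F3 | step 6 | potassium {(E)-[(1R,4R,5R,9S)-4,5-epoxy-13-norcaryophyllan-8-ylidene]methyl}trifluoroborate | [K+].C[C@@]12CC[C@@H]3[C@H](CC3(C)C)/C(=C/[B-](F)(F)F)CC[C@H]1O2
F4 | step 6 | (3S)-3-{(E)-[(1R,4R,5R,9S)-4,5-epoxy-13-norcaryophyllan-8-ylidene]methyl}-5-methylhexanal | C[C@@]12CC[C@@H]3[C@H](CC3(C)C)/C(=C/[C@@H](CC(C)C)CC=O)CC[C@H]1O2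
F5 | step 6 | methyl (7S)-5-hydroxy-7-{(E)-[(1R,4R,5R,9S)-4,5-epoxy-13-norcaryophyllan-8-ylidene]methyl}-2,2,4,4,9-pentamethyl-3-oxodecanoate (both C5 epimers) | C[C@@]12CC[C@@H]3[C@H](CC3(C)C)/C(=C/[C@@H](CC(C)C)CC(O)C(C)(C)C(=O)C(C)(C)C(=O)OC)CC[C@H]1O2
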